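The route rests on disconnecting the C3a–C4 bond of the cyclohexane ring (lactone numbered as hexahydro-2-benzofuran-1(3H)-one: C1 carbonyl, O2, C3, C3a, C4–C7, C7a). The C4 acyl carbon and the oxygen-bearing C3 of the lactone ring are 1,4-related through this bond, so C4 (an ester α-carbon) and C3a (an enol-ether β-carbon) are both natural nucleophiles and are joined by anodic oxidation. One electrolysis closes the six-membered ring, creates the C4 quaternary centre trans to the preset C7a centre and delivers C3 as a dimethyl acetal. The precursor is an acyclic (S)-2-methylheptenoate with a methoxyvinyl group on its quaternary carbon and a silyl ketene acetal at the far end of a three-carbon tether.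

Key step: step 9

Remarks on the chemistry (assumptions, one line each)
- The target SMILES reads as 3S, 3aR, 4S, 7aS, 1'S (C1' = acetoxy-bearing carbon): cis-fused lactone, C4 acyl trans to the lactone carbonyl, H-3 and H-3a cis (side chain on the concave face), C3–O and C1'–O anti.
- Diester 13 has no symmetry axis, because an axis through C2 and C5 of the cyclohexane would have to exchange H and the acetal carbon on C2; C3a is not a stereocentre, but one ester is cis and the other trans to the acetal carbon.
- Lactonisation of a C3 carbinol is therefore not used to tell the two carboxyls apart, since a trans-fused lactone with the side chain on the open face would compete; both esters are cleaved and the cis carboxyl is selected by reversible pseudo-ester formation before C3 is elaborated.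
- Both esters of precursor 12 stay methyl on purpose: unlike esters would make C3a a stereocentre that the electrolysis would have to control.
- The C4 ketone is installed before the side chain, so no ester has to be cleaved in the presence of the base-sensitive α-acetoxy-β-acyloxy ketone.
- Enol ethers 8, 9, 11, 12 and ketene acetal 12 are E/Z mixtures drawn as one isomer (both geometries are lost in step 9); C6 of 11 and C3 of 15, 19, 20 and 21 are epimer mixtures of no consequence.
- 2-(Furan-3-yl)ethanol 16 is taken as a catalogue compound.

Step 1
Reactants: 1 dimethyl 2-methylpropanedioate; 2 1-bromo-3-chloropropane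
Product: 3 dimethyl 2-(3-chloropropyl)-2-methylpropanedioate
Conditions: NaH, DMF, 0 °C to rt
Reagents that add atoms: none
Why: Malonic ester alkylation of the sodium enolate, in which bromide is displaced far faster than chloride, so the chloropropyl chain is installed and no stereocentre is formed.

Step 2
Reactants: 3 dimethyl 2-(3-chloropropyl)-2-methylpropanedioate
Product: 4 (2S)-5-chloro-2-(methoxycarbonyl)-2-methylpentanoic acid
Conditions: pig liver esterase, 0.1 M phosphate buffer pH 7.5, DMSO (20% v/v), rt; then acidification
Reagents that add atoms: water (O)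
Why: Enzymatic desymmetrisation (enantiotopic-group-selective ester hydrolysis) of a prochiral 2-alkyl-2-methylmalonate sets the quaternary centre, short unbranched chains being known to give the (S)-half-ester, and because selectivity in this chain-length range is only moderate the acid is to be enriched by crystallising an amine salt before use.

Step 3
Reactants: 4 (2S)-5-chloro-2-(methoxycarbonyl)-2-methylpentanoic acid
Product: 5 methyl (2S)-5-chloro-2-(hydroxymethyl)-2-methylpentanoate
Conditions: BH3·SMe2, THF, 0 °C to rt; MeOH, then aqueous work-up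
Reagents that add atoms: none
Why: Chemoselective borane reduction of a carboxylic acid in the presence of a methyl ester and an alkyl chloride, which leaves the quaternary centre untouched.

Step 4
Reactants: 5 methyl (2S)-5-chloro-2-(hydroxymethyl)-2-methylpentanoate
Product: 6 methyl (2S)-5-chloro-2-formyl-2-methylpentanoate
Conditions: Dess–Martin periodinane, CH2Cl2, rt
Reagents that add atoms: none
Why: Dess–Martin oxidation of a neopentyl primary alcohol to the aldehyde, which cannot epimerise because its α-carbon is quaternary.

Step 5
Reactants: 6 methyl (2S)-5-chloro-2-formyl-2-methylpentanoate; 7 (methoxymethyl)triphenylphosphonium chloride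
Product: 8 methyl (2S,3E)-2-(3-chloropropyl)-4-methoxy-2-methylbut-3-enoate (E/Z mixture; E drawn)
Conditions: 7, KN(SiMe3)2, THF, 0 °C; then 6, −78 °C to rt
Reagents that add atoms: none
Why: Wittig olefination with the methoxymethylene ylide gives the enol ether, and the non-nucleophilic amide base avoids alkoxide-induced deformylation of the α-formyl ester.

Step 6
Reactants: 8 methyl (2S,3E)-2-(3-chloropropyl)-4-methoxy-2-methylbut-3-enoate
Product: 9 methyl (2S,3E)-2-(3-iodopropyl)-4-methoxy-2-methylbut-3-enoate
Conditions: NaI, acetone, reflux
Reagents that add atoms: sodium iodide ([Na+].[I-])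
Why: Finkelstein halide exchange turns the unreactive primary chloride into the iodide needed for enolate alkylation under conditions that do not touch the enol ether.

Step 7
Reactants: 9 methyl (2S,3E)-2-(3-iodopropyl)-4-methoxy-2-methylbut-3-enoate; 10 methyl propanoate
Product: 11 dimethyl (2S)-2-[(E)-2-methoxyethenyl]-2,6-dimethylheptanedioate (C6 epimers)
Conditions: 10, LiN(iPr)2, THF, −78 °C; then 9, DMPU, −78 to −20 °C
Reagents that add atoms: none
Why: SN2 alkylation of the lithium enolate of methyl propanoate by a primary iodide, the only other ester being quaternary and hindered, with C6 formed as a mixture that is erased in the next step.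

Step 8
Reactants: 11 dimethyl (2S)-2-[(E)-2-methoxyethenyl]-2,6-dimethylheptanedioate
Product: 12 methyl (2S,6Z)-7-{[tert-butyl(dimethyl)silyl]oxy}-7-methoxy-2-[(E)-2-methoxyethenyl]-2,6-dimethylhept-6-enoate
Conditions: TBSCl, LiN(iPr)2 (added last), THF–DMPU, −78 °C to rt; non-aqueous work-up
Reagents that add atoms: tert-butyl(chloro)dimethylsilane, TBSCl (CC(C)(C)[Si](C)(C)Cl)
Why: Kinetic enolisation and O-silylation (silyl ketene acetal formation) at the only enolisable ester, with the silyl chloride present from the start so that the enolate is trapped before it can undergo Dieckmann condensation.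

Step 9
Reactants: 12 methyl (2S,6Z)-7-{[tert-butyl(dimethyl)silyl]oxy}-7-methoxy-2-[(E)-2-methoxyethenyl]-2,6-dimethylhept-6-enoate
Product: 13 dimethyl (1S,3S)-2-(dimethoxymethyl)-1,3-dimethylcyclohexane-1,3-dicarboxylate
Conditions: reticulated vitreous carbon anode, Pt cathode, undivided cell, constant current, 2.2 F mol−1, 0.1 M LiClO4 in MeOH–CH2Cl2 (1:4), 2,6-lutidine, rt
Reagents that add atoms: methanol (CO)
Why: Proposed new method: one-electron oxidation at the anode should occur at the silyl ketene acetal, the more electron-rich of the two olefins, and the radical cation is attacked at C4 by the nucleophilic β-carbon (C3a) of the enol ether; loss of a second electron, capture of the C3 oxocarbenium ion by methanol and transfer of the silyl group to methanol then give the acetal and the C4 methyl ester. The closest known reaction type is the intramolecular anodic olefin coupling in which an enol ether traps an enol ether, ketene dithioacetal or N,O-ketene acetal radical cation, together with the anodic coupling of silyl enol ethers with furans, both of which build quaternary carbons; a silyl ketene acetal as the oxidised partner has not been shown. The cyclohexane ring closes in a 6-exo mode with respect to both double bonds. The one new stereocentre, C4, is controlled by the preset C7a centre through a chair-like transition state in which the bulky silyloxy(methoxy)-substituted terminus is pseudo-equatorial, the C4 methyl group is therefore axial and C7a places its ester, not its methyl group, in the syn-axial position, which leads to the trans diester. The step needs trans over cis (achiral) selectivity and C–C bond formation that outruns methanolysis of the ketene acetal; the first is secured by the size of the silyl ketene acetal terminus and the second by its tetrasubstituted tert-butyldimethylsilyl form, the lutidine buffer and the low methanol content. C3a is not a stereocentre in 13 because its two ring neighbours are alike in constitution and configuration, so nothing else has to be controlled.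

Step 10
Reactants: 13 dimethyl (1S,3S)-2-(dimethoxymethyl)-1,3-dimethylcyclohexane-1,3-dicarboxylate
Product: 15 (3aR,4S,7aS)-3-methoxy-4,7a-dimethyl-1-oxooctahydro-2-benzofuran-4-carboxylic acid (C3 anomers), via diacid acetal 14 (not isolated)
Conditions: NaSEt, DMF, 100 °C; aq. HCl work-up; then camphorsulfonic acid (cat.), CH2Cl2, rt
Reagents that add atoms: none
Why: SN2 O-demethylation of the two hindered methyl esters by thiolate is followed by acid-catalysed, reversible cyclisation of the acetal onto a carboxyl (pseudo-ester formation), in which the cis-fused γ-lactone is expected as the thermodynamic product, so that the carboxyl cis to C3 becomes C1, C3a becomes R and the trans carboxyl on C4 stays free.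

Step 11
Reactants: 16 2-(furan-3-yl)ethanol
Product: 17 3-(2-iodoethyl)furan
Conditions: I2, PPh3, imidazole, CH2Cl2, 0 °C to rt
Reagents that add atoms: iodine (II)
Why: Appel-type iodination of a primary alcohol under buffered conditions that the furan tolerates.

Step 12
Reactants: 17 3-(2-iodoethyl)furan
Product: 18 [2-(furan-3-yl)ethyl](iodo)zinc (THF solution)
Conditions: Zn dust (activated), LiCl, THF, 40 °C
Reagents that add atoms: zinc ([Zn])
Why: Direct insertion of zinc into a primary alkyl iodide, accelerated by LiCl, gives the functional-group-tolerant alkylzinc iodide.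

Step 13
Reactants: 15 (3aR,4S,7aS)-3-methoxy-4,7a-dimethyl-1-oxooctahydro-2-benzofuran-4-carboxylic acid; 18 [2-(furan-3-yl)ethyl](iodo)zinc
Product: 20 (3aR,4S,7aS)-4-[3-(furan-3-yl)propanoyl]-3-methoxy-4,7a-dimethylhexahydro-2-benzofuran-1(3H)-one, via acid chloride 19 (not isolated)
Conditions: 15, 1-chloro-N,N,2-trimethylprop-1-en-1-amine, CH2Cl2, 0 °C to rt; then 18, Pd(PPh3)4 (5 mol %), THF, 0 °C to rt
Reagents that add atoms: none
Why: Negishi acylation, in which the hindered acid is turned into its chloride under neutral conditions and coupled with the alkylzinc iodide under palladium catalysis, leaves the lactone, the acetal and the furan untouched and stops at the ketone.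

Step 14
Reactants: 20 (3aR,4S,7aS)-4-[3-(furan-3-yl)propanoyl]-3-methoxy-4,7a-dimethylhexahydro-2-benzofuran-1(3H)-one
Product: 21 (3aR,4S,7aS)-4-[3-(furan-3-yl)propanoyl]-3-hydroxy-4,7a-dimethylhexahydro-2-benzofuran-1(3H)-one (lactol, in equilibrium with the open aldehyde acid)
Conditions: 1 M HCl, THF, rt
Reagents that add atoms: water (O)
Why: Mild acid hydrolysis of the cyclic acyloxy acetal frees the lactol without opening the 3-alkylfuran.

Step 15
Reactants: 21 (3aR,4S,7aS)-4-[3-(furan-3-yl)propanoyl]-3-hydroxy-4,7a-dimethylhexahydro-2-benzofuran-1(3H)-one; 22 1-hydroxypropan-2-one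
Product: 24 (3S,3aR,4S,7aS)-4-[3-(furan-3-yl)propanoyl]-3-[(1S)-1-hydroxy-2-oxopropyl]-4,7a-dimethylhexahydro-2-benzofuran-1(3H)-one, via seco acid 23 (not isolated)
Conditions: 22 (excess), L-proline (30 mol %), DMSO, rt; aqueous work-up; then EDC·HCl, DMAP (cat.), CH2Cl2, 0 °C
Reagents that add atoms: none
Why: Proline-catalysed enamine aldol addition of hydroxyacetone to the open aldehyde form gives the anti-1,2-diol with C3 and C1' both set as S by the L catalyst (the two quaternary neighbours of C3a being of similar size, catalyst control should dominate), and carbodiimide lactonisation can only use the single remaining carboxyl, which forces the cis-fused γ-lactone with the side chain on the concave face.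

Step 16
Reactants: 24 (3S,3aR,4S,7aS)-4-[3-(furan-3-yl)propanoyl]-3-[(1S)-1-hydroxy-2-oxopropyl]-4,7a-dimethylhexahydro-2-benzofuran-1(3H)-one
Product: 25 (1S)-1-{(3S,3aR,4S,7aS)-4-[3-(furan-3-yl)propanoyl]-4,7a-dimethyl-1-oxooctahydro-2-benzofuran-3-yl}-2-oxopropyl acetate (CNP0170401.2)
Conditions: Ac2O, pyridine, DMAP (cat.), CH2Cl2, 0 °C
Reagents that add atoms: acetic anhydride (CC(=O)OC(C)=O)
Why: Nucleophile-catalysed O-acetylation of the only free hydroxyl at low temperature, mild enough to avoid β-elimination of the lactone carboxylate.

Compound list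
1 | dimethyl 2-methylpropanedioate (dimethyl methylmalonate) | COC(=O)C(C)C(=O)OC | starting material
2 | 1-bromo-3-chloropropane | ClCCCBr | starting material
3 | dimethyl 2-(3-chloropropyl)-2-methylpropanedioate | COC(=O)C(C)(CCCCl)C(=O)OC | intermediate
4 | (2S)-5-chloro-2-(methoxycarbonyl)-2-methylpentanoic acid | OC(=O)[C@@](C)(C(=O)OC)CCCCl | intermediate
5 | methyl (2S)-5-chloro-2-(hydroxymethyl)-2-methylpentanoate | OC[C@@](C)(C(=O)OC)CCCCl | intermediate
6 | methyl (2S)-5-chloro-2-formyl-2-methylpentanoate | O=C[C@@](C)(C(=O)OC)CCCCl | intermediate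
7 | (methoxymethyl)triphenylphosphonium chloride | [Cl-].COC[P+](c1ccccc1)(c1ccccc1)c1ccccc1 | starting material
8 | methyl (2S,3E)-2-(3-chloropropyl)-4-methoxy-2-methylbut-3-enoate | CO/C=C/[C@@](C)(C(=O)OC)CCCCl | intermediate
9 | methyl (2S,3E)-2-(3-iodopropyl)-4-methoxy-2-methylbut-3-enoate | CO/C=C/[C@@](C)(C(=O)OC)CCCI | intermediate
10 | methyl propanoate | CCC(=O)OC | starting material
11 | dimethyl (2S)-2-[(E)-2-methoxyethenyl]-2,6-dimethylheptanedioate | CO/C=C/[C@@](C)(C(=O)OC)CCCC(C)C(=O)OC | intermediate
12 | methyl (2S,6Z)-7-{[tert-butyl(dimethyl)silyl]oxy}-7-methoxy-2-[(E)-2-methoxyethenyl]-2,6-dimethylhept-6-enoate | CO/C=C/[C@@](C)(C(=O)OC)CCC/C(C)=C(/OC)O[Si](C)(C)C(C)(C)C | intermediate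
13 | dimethyl (1S,3S)-2-(dimethoxymethyl)-1,3-dimethylcyclohexane-1,3-dicarboxylate | COC(OC)C1[C@@](C)(C(=O)OC)CCC[C@]1(C)C(=O)OC | intermediate
14 | (1S,3S)-2-(dimethoxymethyl)-1,3-dimethylcyclohexane-1,3-dicarboxylic acid | COC(OC)C1[C@@](C)(C(=O)O)CCC[C@]1(C)C(=O)O | intermediate
15 | (3aR,4S,7aS)-3-methoxy-4,7a-dimethyl-1-oxooctahydro-2-benzofuran-4-carboxylic acid | COC1OC(=O)[C@@]2(C)CCC[C@](C)(C(=O)O)[C@@H]12 | intermediate
16 | 2-(furan-3-yl)ethanol | OCCc1ccoc1 | starting material
17 | 3-(2-iodoethyl)furan | ICCc1ccoc1 | intermediate
18 | [2-(furan-3-yl)ethyl](iodo)zinc | I[Zn]CCc1ccoc1 | intermediate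
19 | (3aS,4S,7aS)-3-methoxy-4,7a-dimethyl-1-oxooctahydro-2-benzofuran-4-carbonyl chloride | COC1OC(=O)[C@@]2(C)CCC[C@](C)(C(Cl)=O)[C@@H]12 | intermediate
20 | (3aR,4S,7aS)-4-[3-(furan-3-yl)propanoyl]-3-methoxy-4,7a-dimethylhexahydro-2-benzofuran-1(3H)-one | COC1OC(=O)[C@@]2(C)CCC[C@](C)(C(=O)CCc3ccoc3)[C@@H]12 | intermediate
21 | (3aR,4S,7aS)-4-[3-(furan-3-yl)propanoyl]-3-hydroxy-4,7a-dimethylhexahydro-2-benzofuran-1(3H)-one | OC1OC(=O)[C@@]2(C)CCC[C@](C)(C(=O)CCc3ccoc3)[C@@H]12 | intermediate
22 | 1-hydroxypropan-2-one (hydroxyacetone) | CC(=O)CO | starting material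
23 | (1S,2R,3S)-2-[(1S,2S)-1,2-dihydroxy-3-oxobutyl]-3-[3-(furan-3-yl)propanoyl]-1,3-dimethylcyclohexane-1-carboxylic acid | O[C@H](C(C)=O)[C@@H](O)[C@H]1[C@@](C)(C(=O)O)CCC[C@]1(C)C(=O)CCc1ccoc1 | intermediate
24 | (3S,3aR,4S,7aS)-4-[3-(furan-3-yl)propanoyl]-3-[(1S)-1-hydroxy-2-oxopropyl]-4,7a-dimethylhexahydro-2-benzofuran-1(3H)-one | O[C@H](C(C)=O)[C@H]1OC(=O)[C@@]2(C)CCC[C@](C)(C(=O)CCc3ccoc3)[C@@H]12 | intermediate
25 | (1S)-1-{(3S,3aR,4S,7aS)-4-[3-(furan-3-yl)propanoyl]-4,7a-dimethyl-1-oxooctahydro-2-benzofuran-3-yl}-2-oxopropyl acetate | CC(=O)O[C@H](C(C)=O)[C@H]1OC(=O)[C@@]2(C)CCC[C@](C)(C(=O)CCc3ccoc3)[C@@H]12 | target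

Total step count: 16. Longest linear sequence: 14 steps (steps 1–10 and 13–16); steps 11 and 12 form the side branch.

Steps most likely to fail

1. Step 9 (Proposed new method). The ketene acetal may be protodesilylated by methanol, or its radical cation captured by solvent, before the slow bond formation between a fully substituted carbon and a neopentyl carbon takes place; the chair preference may also be too weak, so that the cis diester is formed alongside the trans one. Fallback by known atom-transfer radical chemistry, setting out from 11: deprotonation with LiN(iPr)2 and bromination of the enolate with CBr4 at −78 °C should give dimethyl (2S)-6-bromo-2-[(E)-2-methoxyethenyl]-2,6-dimethylheptanedioate F1. CuBr with tris(2-pyridylmethyl)amine in methanol containing 2,6-lutidine should then bring about a Kharasch-type bromine-atom-transfer 6-exo cyclisation, the electrophilic tertiary α-ester radical adding to the enol-ether β-carbon (C3a). The α-bromo ether so formed is solvolysed by methanol to the dimethyl acetal, and the route is rejoined at 13.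

2. Step 15. The aldehyde is present mostly as the lactol and is flanked by two quaternary carbons, so enamine addition may be too slow, and catalyst control of the aldehyde face may be eroded. Fallback, setting out from 21: Wittig olefination of the lactol with 1-(triphenylphosphoranylidene)propan-2-one in hot toluene should give (1S,2R,3S)-3-[3-(furan-3-yl)propanoyl]-1,3-dimethyl-2-[(1E)-3-oxobut-1-en-1-yl]cyclohexane-1-carboxylic acid F2. Amine-catalysed asymmetric Weitz–Scheffer epoxidation (9-amino-9-deoxy-epi-cinchona alkaloid trifluoroacetate salt, aqueous H2O2, with the pseudoenantiomer that gives the (2R,3S)-oxirane) should give (1S,2R,3S)-2-[(2R,3S)-3-acetyloxiran-2-yl]-3-[3-(furan-3-yl)propanoyl]-1,3-dimethylcyclohexane-1-carboxylic acid F3. The carboxyl then opens the epoxide at C3 in a 5-exo fashion with inversion (catalytic camphorsulfonic acid), which gives the anti hydroxy lactone and rejoins the route at 24.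

3. Step 2. Discrimination between the two enantiotopic esters may be insufficient for a chain of this length, leaving material of low enantiomeric purity that salt crystallisation cannot fully correct. Fallback by covalent resolution, setting out from 3: KOH (1 equiv) in methanol should give racemic 5-chloro-2-(methoxycarbonyl)-2-methylpentanoic acid F4. Oxalyl chloride followed by the lithium salt of (4S)-4-benzyl-1,3-oxazolidin-2-one gives two diastereomeric imides, from which methyl (2S)-2-{[(4S)-4-benzyl-2-oxo-1,3-oxazolidin-3-yl]carbonyl}-5-chloro-2-methylpentanoate F5 is separated by chromatography. LiBH4 (THF, one equivalent of MeOH, 0 °C) reduces only the imide carbonyl, releasing the auxiliary and rejoining the route at 5.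

Further compounds
F1 | step 9 | dimethyl (2S)-6-bromo-2-[(E)-2-methoxyethenyl]-2,6-dimethylheptanedioate | CO/C=C/[C@@](C)(C(=O)OC)CCCC(C)(Br)C(=O)OC
F2 | step 15 | (1S,2R,3S)-3-[3-(furan-3-yl)propanoyl]-1,3-dimethyl-2-[(1E)-3-oxobut-1-en-1-yl]cyclohexane-1-carboxylic acid | CC(=O)/C=C/[C@H]1[C@@](C)(C(=O)O)CCC[C@]1(C)C(=O)CCc1ccoc1
F3 | step 15 | (1S,2R,3S)-2-[(2R,3S)-3-acetyloxiran-2-yl]-3-[3-(furan-3-yl)propanoyl]-1,3-dimethylcyclohexane-1-carboxylic acid | CC(=O)[C@H]1O[C@@H]1[C@H]2[C@@](C)(C(=O)O)CCC[C@]2(C)C(=O)CCc2ccoc2
F4 | step 2 | racemic 5-chloro-2-(methoxycarbonyl)-2-methylpentanoic acid | OC(=O)C(C)(C(=O)OC)CCCCl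
F5 | step 2 | methyl (2S)-2-{[(4S)-4-benzyl-2-oxo-1,3-oxazolidin-3-yl]carbonyl}-5-chloro-2-methylpentanoate | COC(=O)[C@@](C)(CCCCl)C(=O)N1[C@@H](Cc2ccccc2)COC1=O
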